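**Strategy**

Everything rests on opening ring C at its carbonyl carbon and its ether oxygen. C4 stands alone between C4a and C3, and O1 links C8a to C2, so the pyranone reduces to an ortho-iodophenol (ring A), carbon monoxide and a ring B arylacetylene. One palladium-catalysed carbonylative annulation forges C4a–C4, C4–C3 and O1–C2 and gives the flat flavone. Its precursor is a phloroglucinol-derived iodophenol that already carries the (R)-lavandulyl chain and has one free hydroxyl, ortho to iodine, with both other oxygens as MOM ethers. The side-chain centre comes from an auxiliary-controlled alkylation; C2 is set last but one by catalyst-controlled conjugate reduction.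

Key step: step 13

Remark on the chemistry: the side-chain stereocentre is set in step 2 and never touched again; it is S in 5, 6, 7 and 12 and R from 13 on only because the CIP rank of its CH2 arm changes when O, I or Zn is replaced by the aryl carbon. "(R)-Lavandulyl" below means (2R)-5-methyl-2-(prop-1-en-2-yl)hex-4-en-1-yl.

**Route**

Step 1
Reactants: 1 (S)-4-benzyl-1,3-oxazolidin-2-one; 2 3-methylbut-2-enoyl chloride
Product: 3 (S)-4-benzyl-3-(3-methylbut-2-enoyl)-1,3-oxazolidin-2-one
Conditions: n-BuLi, THF, −78 °C; then 2, −78 → 0 °C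
Reagents that add atoms: none
Why: N-acylation of the lithiated oxazolidinone by the acid chloride is the standard way to load an Evans auxiliary and forms no stereocentre.

Step 2
Reactants: 3 (S)-4-benzyl-3-(3-methylbut-2-enoyl)-1,3-oxazolidin-2-one; 4 prenyl bromide (1-bromo-3-methylbut-2-ene)
Product: 5 (4S)-4-benzyl-3-[(2S)-5-methyl-2-(prop-1-en-2-yl)hex-4-enoyl]-1,3-oxazolidin-2-one
Conditions: NaN(SiMe3)2, THF, −78 °C; then 4, −78 → −40 °C; AcOH quench at −78 °C
Reagents that add atoms: none
Why: Evans alkylation in its deconjugative form, in which γ-deprotonation gives the chelated (Z)-dienolate that reacts at the α-carbon with prenyl bromide (SN2) on the face opposite the benzyl group, setting the (2S) centre of the lavandulyl skeleton, the minor diastereomer being removed by chromatography.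

Step 3
Reactants: 5 (4S)-4-benzyl-3-[(2S)-5-methyl-2-(prop-1-en-2-yl)hex-4-enoyl]-1,3-oxazolidin-2-one
Product: 6 (S)-lavandulol, (2S)-5-methyl-2-(prop-1-en-2-yl)hex-4-en-1-ol
Conditions: LiBH4, H2O (1 equiv), Et2O, 0 °C
Reagents that add atoms: none
Why: Reductive cleavage of the N-acyl oxazolidinone by borohydride releases the primary alcohol and the auxiliary without touching the α-centre or the two alkenes.

Step 4
Reactants: 6 (S)-lavandulol
Product: 7 (S)-lavandulyl iodide, (3S)-3-(iodomethyl)-2,6-dimethylhepta-1,5-diene
Conditions: PPh3, imidazole, I2 (premixed), CH2Cl2, 0 °C → rt, dark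
Reagents that add atoms: iodine, II
Why: Appel-type iodination replaces the primary hydroxyl by SN2 at the CH2 carbon, one atom away from the stereocentre, which therefore keeps its configuration.

Step 5
Reactants: 8 phloroglucinol
Product: 9 3,5-bis(methoxymethoxy)phenol
Conditions: MOMCl (2.1 equiv), i-Pr2NEt, DMF, 0 °C → rt
Reagents that add atoms: chloromethyl methyl ether, COCCl
Why: Williamson-type acetal etherification with a limiting amount of MOMCl gives a statistical mixture from which the bis-ether is separated at this cheap stage.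

Step 6
Reactants: 9 3,5-bis(methoxymethoxy)phenol
Product: 10 2-iodo-3,5-bis(methoxymethoxy)phenol
Conditions: NIS (1.0 equiv), CH2Cl2, −78 → −40 °C, dark
Reagents that add atoms: N-iodosuccinimide, O=C1CCC(=O)N1I
Why: Electrophilic aromatic iodination of the phenol should go ortho to the hydroxyl (between OH and OMOM) because the para position is buttressed by two MOM ethers, and the two ortho positions of 9 are equivalent.

Step 7
Reactants: 10 2-iodo-3,5-bis(methoxymethoxy)phenol
Product: 11 tert-butyl[2-iodo-3,5-bis(methoxymethoxy)phenoxy]dimethylsilane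
Conditions: TBSCl, imidazole, DMF, rt
Reagents that add atoms: tert-butyldimethylsilyl chloride, CC(C)(C)[Si](C)(C)Cl
Why: O-silylation masks the acidic phenol, which would otherwise protonate the alkylzinc reagent of the next step.

Step 8
Reactants: 7 (S)-lavandulyl iodide; 11 tert-butyl[2-iodo-3,5-bis(methoxymethoxy)phenoxy]dimethylsilane
Product: 13 tert-butyl{2-[(R)-lavandulyl]-3,5-bis(methoxymethoxy)phenoxy}dimethylsilane, via (S)-lavandulylzinc iodide 12 (not isolated)
Conditions: 7, Zn dust (activated with BrCH2CH2Br and Me3SiCl), LiCl, THF, 35 °C; then 11, Pd(OAc)2 (3 mol %), SPhos (6 mol %), THF, 25 → 45 °C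
Reagents that add atoms: none
Why: Negishi coupling, in which zinc inserts into the primary C–I bond to give 12, which transmetalates to the arylpalladium iodide from 11 and reductively eliminates faster than β-hydride elimination under the bulky biarylphosphine, while the stereocentre, β to zinc, takes no part.

Step 9
Reactants: 13 tert-butyl{2-[(R)-lavandulyl]-3,5-bis(methoxymethoxy)phenoxy}dimethylsilane
Product: 14 2-[(R)-lavandulyl]-3,5-bis(methoxymethoxy)phenol
Conditions: Bu4NF, AcOH (1:1), THF, 0 °C
Reagents that add atoms: none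
Why: Fluoride-mediated desilylation under buffered, near-neutral conditions frees the phenol and leaves the MOM acetals and the alkenes alone.

Step 10
Reactants: 14 2-[(R)-lavandulyl]-3,5-bis(methoxymethoxy)phenol
Product: 15 2-iodo-6-[(R)-lavandulyl]-3,5-bis(methoxymethoxy)phenol
Conditions: NIS (1.0 equiv), CH2Cl2, −78 °C, dark; cold aqueous Na2S2O3 quench
Reagents that add atoms: N-iodosuccinimide, O=C1CCC(=O)N1I
Why: Electrophilic aromatic iodination of this very electron-rich phenol with exactly one equivalent of NIS should outpace reaction at the side-chain alkenes and go to the only free ortho position (the later C4a) in preference to the para position flanked by two MOM ethers.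

Step 11
Reactants: 16 2,4-dihydroxy-5-methoxybenzaldehyde
Product: 17 5-methoxy-2,4-bis(methoxymethoxy)benzaldehyde
Conditions: NaH (2.4 equiv), MOMCl (2.5 equiv), DMF, 0 °C → rt
Reagents that add atoms: chloromethyl methyl ether, COCCl
Why: Williamson-type O-alkylation of both sodium phenoxides protects the two hydroxyls, the strong base being needed for the one that is hydrogen-bonded to the aldehyde.

Step 12
Reactants: 17 5-methoxy-2,4-bis(methoxymethoxy)benzaldehyde
Product: 18 1-ethynyl-5-methoxy-2,4-bis(methoxymethoxy)benzene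
Conditions: dimethyl (1-diazo-2-oxopropyl)phosphonate, K2CO3, MeOH, 0 °C → rt
Reagents that add atoms: dimethyl (1-diazo-2-oxopropyl)phosphonate, COP(=O)(OC)C(=[N+]=[N-])C(C)=O
Why: Ohira–Bestmann homologation, in which methanolysis of the reagent gives the Seyferth–Gilbert anion that condenses with the non-enolisable aldehyde and loses N2 with a 1,2-shift to give the terminal alkyne under conditions that spare the MOM ethers.

Step 13
Reactants: 15 2-iodo-6-[(R)-lavandulyl]-3,5-bis(methoxymethoxy)phenol; 18 1-ethynyl-5-methoxy-2,4-bis(methoxymethoxy)benzene (1.3 equiv)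
Product: 21 8-[(R)-lavandulyl]-5,7,2',4'-tetrakis(methoxymethoxy)-5'-methoxyflavone, via ynone 19 (not isolated), via enaminone 20 (not isolated)
Conditions: PdCl2(PPh3)2 (5 mol %), Et2NH (solvent and base), CO (20 bar), 120 °C, autoclave
Reagents that add atoms: carbon monoxide, [C-]#[O+]
Why: Zerovalent palladium, formed in the flask from PdCl2(PPh3)2, inserts into the C4a–I bond, CO inserts to give the aroylpalladium iodide, and amine-assisted transfer of the alkynyl group followed by reductive elimination gives ynone 19; Et2NH then adds to 19 to give enaminone 20, whose β-carbon is attacked by the ortho hydroxyl with loss of Et2NH. The closest known reaction is the palladium-catalysed carbonylative, copper-free Sonogashira-type annulation of ortho-iodophenols with terminal alkynes to flavones, of which this doubly flanked iodide is a hindered case. Ring C closes in a 6-endo mode by addition–elimination at the enaminone β-carbon, which forms O1–C2. No stereocentre is formed and the side-chain centre is remote from every reacting atom. The step needs carbonylative over direct coupling, six- over five-membered closure and the right hydroxyl: CO pressure and the electron-rich arylpalladium favour CO insertion, the secondary amine channels the ynone through the enaminone to the flavone and not the aurone, and 15 has a single free hydroxyl, ortho to iodine, with the C5 oxygen capped as its MOM ether.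

Step 14
Reactants: 21 8-[(R)-lavandulyl]-5,7,2',4'-tetrakis(methoxymethoxy)-5'-methoxyflavone
Product: 22 (2S)-8-[(R)-lavandulyl]-5,7,2',4'-tetrakis(methoxymethoxy)-5'-methoxyflavanone
Conditions: Cu(OAc)2 (5 mol %), (S)-DTBM-SEGPHOS (5.5 mol %), (EtO)2MeSiH, t-BuOH, toluene, 0 °C → rt; neutral work-up
Reagents that add atoms: none
Why: Copper hydride-catalysed asymmetric conjugate reduction of a β,β-disubstituted enone, in which the bisphosphine-ligated CuH delivers hydride to the Re face of C2 under catalyst control to give the (2S) copper enolate that t-BuOH protonates at C3, the isolated alkenes and acetals being inert, and the ligand antipode is to be used should the first run show the opposite sense.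

Step 15
Reactants: 22 (2S)-8-[(R)-lavandulyl]-5,7,2',4'-tetrakis(methoxymethoxy)-5'-methoxyflavanone
Product: 23 CNP0323048.1, (2S)-2-(2,4-dihydroxy-5-methoxyphenyl)-5,7-dihydroxy-8-[(R)-lavandulyl]-2,3-dihydro-4H-chromen-4-one
Conditions: 1 M HCl in MeOH/H2O, 40 °C
Reagents that add atoms: none
Why: Acid-catalysed acetal exchange with methanol removes the four MOM ethers, and dilute acid at moderate temperature should spare the lavandulyl alkenes and the C2 centre, whose epimerisation by ring opening is a base-mediated process.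

**Compound list**

1 | (S)-4-benzyl-1,3-oxazolidin-2-one | O=C1N[C@@H](Cc2ccccc2)CO1 | starting material
2 | 3-methylbut-2-enoyl chloride | CC(C)=CC(=O)Cl | starting material
3 | (S)-4-benzyl-3-(3-methylbut-2-enoyl)-1,3-oxazolidin-2-one | CC(C)=CC(=O)N1[C@@H](Cc2ccccc2)COC1=O | intermediate
4 | prenyl bromide (1-bromo-3-methylbut-2-ene) | CC(C)=CCBr | starting material
5 | (4S)-4-benzyl-3-[(2S)-5-methyl-2-(prop-1-en-2-yl)hex-4-enoyl]-1,3-oxazolidin-2-one | C=C(C)[C@H](CC=C(C)C)C(=O)N1[C@@H](Cc2ccccc2)COC1=O | intermediate
6 | (S)-lavandulol, (2S)-5-methyl-2-(prop-1-en-2-yl)hex-4-en-1-ol | C=C(C)[C@H](CC=C(C)C)CO | intermediate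
7 | (S)-lavandulyl iodide, (3S)-3-(iodomethyl)-2,6-dimethylhepta-1,5-diene | C=C(C)[C@H](CC=C(C)C)CI | intermediate
8 | phloroglucinol | Oc1cc(O)cc(O)c1 | starting material
9 | 3,5-bis(methoxymethoxy)phenol | COCOc1cc(O)cc(OCOC)c1 | intermediate
10 | 2-iodo-3,5-bis(methoxymethoxy)phenol | COCOc1cc(O)c(I)c(OCOC)c1 | intermediate
11 | tert-butyl[2-iodo-3,5-bis(methoxymethoxy)phenoxy]dimethylsilane | COCOc1cc(O[Si](C)(C)C(C)(C)C)c(I)c(OCOC)c1 | intermediate
12 | (S)-lavandulylzinc iodide, [(2S)-5-methyl-2-(prop-1-en-2-yl)hex-4-en-1-yl]zinc iodide | C=C(C)[C@H](CC=C(C)C)C[Zn]I | intermediate (not isolated)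
13 | tert-butyl{2-[(R)-lavandulyl]-3,5-bis(methoxymethoxy)phenoxy}dimethylsilane | C=C(C)[C@H](CC=C(C)C)Cc1c(O[Si](C)(C)C(C)(C)C)cc(OCOC)cc1OCOC | intermediate
14 | 2-[(R)-lavandulyl]-3,5-bis(methoxymethoxy)phenol | C=C(C)[C@H](CC=C(C)C)Cc1c(O)cc(OCOC)cc1OCOC | intermediate
15 | 2-iodo-6-[(R)-lavandulyl]-3,5-bis(methoxymethoxy)phenol | C=C(C)[C@H](CC=C(C)C)Cc1c(OCOC)cc(OCOC)c(I)c1O | intermediate
16 | 2,4-dihydroxy-5-methoxybenzaldehyde | COc1cc(C=O)c(O)cc1O | starting material
17 | 5-methoxy-2,4-bis(methoxymethoxy)benzaldehyde | COCOc1cc(OCOC)c(C=O)cc1OC | intermediate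
18 | 1-ethynyl-5-methoxy-2,4-bis(methoxymethoxy)benzene | C#Cc1cc(OC)c(OCOC)cc1OCOC | intermediate
19 | ynone, 1-{2-hydroxy-3-[(R)-lavandulyl]-4,6-bis(methoxymethoxy)phenyl}-3-[5-methoxy-2,4-bis(methoxymethoxy)phenyl]prop-2-yn-1-one | C=C(C)[C@H](CC=C(C)C)Cc1c(OCOC)cc(OCOC)c(C(=O)C#Cc2cc(OC)c(OCOC)cc2OCOC)c1O | intermediate (not isolated)
20 | enaminone, 3-(diethylamino)-1-{2-hydroxy-3-[(R)-lavandulyl]-4,6-bis(methoxymethoxy)phenyl}-3-[5-methoxy-2,4-bis(methoxymethoxy)phenyl]prop-2-en-1-one (alkene geometry not defined) | C=C(C)[C@H](CC=C(C)C)Cc1c(OCOC)cc(OCOC)c(C(=O)C=C(N(CC)CC)c2cc(OC)c(OCOC)cc2OCOC)c1O | intermediate (not isolated)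
21 | 8-[(R)-lavandulyl]-5,7,2',4'-tetrakis(methoxymethoxy)-5'-methoxyflavone | C=C(C)[C@H](CC=C(C)C)Cc1c(OCOC)cc(OCOC)c2c1OC(c1cc(OC)c(OCOC)cc1OCOC)=CC2=O | intermediate
22 | (2S)-8-[(R)-lavandulyl]-5,7,2',4'-tetrakis(methoxymethoxy)-5'-methoxyflavanone | C=C(C)[C@H](CC=C(C)C)Cc1c(OCOC)cc(OCOC)c2c1O[C@H](c1cc(OC)c(OCOC)cc1OCOC)CC2=O | intermediate
23 | CNP0323048.1, (2S)-2-(2,4-dihydroxy-5-methoxyphenyl)-5,7-dihydroxy-8-[(2R)-5-methyl-2-(prop-1-en-2-yl)hex-4-en-1-yl]-2,3-dihydro-4H-chromen-4-one | C=C(C)[C@H](CC=C(C)C)Cc1c(O)cc(O)c2c1O[C@H](c1cc(OC)c(O)cc1O)CC2=O | target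

**Step count**

Total: 15 steps. Longest linear sequence: 10 steps (1, 2, 3, 4, 8, 9, 10, 13, 14, 15).

**Three steps most likely to fail**

1. Step 13. Oxidative addition and CO insertion at the C–I bond flanked by OH and OMOM may be slow enough that CO-free alkynylation (leading to five-membered closure) or aminocarbonylation by Et2NH takes over.
Fallback: it sets out from 18 and 15 and rejoins the route at ynone 19. Alkyne 18 is lithiated (n-BuLi, THF, −78 °C) and acylated with N-methoxy-N-methylcarbamoyl chloride to give the alkynyl Weinreb amide N-methoxy-N-methyl-3-[5-methoxy-2,4-bis(methoxymethoxy)phenyl]prop-2-ynamide F1. Iodophenol 15 is treated with n-BuLi (2.1 equiv, THF, −78 °C), which removes the phenolic proton and then exchanges iodine for lithium to give lithium 2-lithio-6-[(R)-lavandulyl]-3,5-bis(methoxymethoxy)phenoxide F2. Acylation of F2 by F1 and an aqueous NH4Cl quench give 19, and Et2NH in EtOH at room temperature then closes ring C through 20 to 21. C4a–C4 is made by polar acylation, so neither CO insertion nor palladium is needed.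

2. Step 14. Facial discrimination at C2 may be poor because of the ortho-substituted ring B and the peri C5 ether; the C4 carbonyl may also be reduced further, or the enolate may open ring C by β-elimination of the phenoxide.
Fallback: it sets out from 21 and rejoins at 22. Non-selective 1,4-reduction of 21 with LiBH(s-Bu)3 (THF, −78 °C) gives the tetrakis-MOM flavanone as a mixture of C2 epimers F3. Asymmetric transfer hydrogenation (Cp*RhCl[(R,R)-TsDPEN] or its antipode, whichever is matched to the 2R epimer, HCO2H/Et3N) then serves as a kinetic resolution. It reduces the 2R epimer to the cis-(2R,4R)-flavan-4-ol F4 and leaves 22, and ketone and alcohol are separated by chromatography.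

3. Step 10. The iodinating agent may attack para to the hydroxyl, or engage the side-chain alkenes (iodoetherification with the neighbouring phenol) on material that already carries the chiral chain.
Fallback: it sets out from 9 (with zinc reagent 12 made as in step 8) and rejoins at 15. Phenol 9 is iodinated at both ortho positions with two equivalents of NIS to give 2,6-diiodo-3,5-bis(methoxymethoxy)phenol F5, a twofold-symmetric compound from which any isomer formed by para attack is removed at this cheap stage. Silylation (TBSCl, imidazole) gives tert-butyl[2,6-diiodo-3,5-bis(methoxymethoxy)phenoxy]dimethylsilane F6. Negishi coupling of 12 with an excess of F6, whose two iodides are equivalent, gives tert-butyl{2-iodo-6-[(R)-lavandulyl]-3,5-bis(methoxymethoxy)phenoxy}dimethylsilane F7, and buffered fluoride releases 15. No electrophilic iodine then meets the alkenes.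

**Further compounds**

F1 | step 13 | N-methoxy-N-methyl-3-[5-methoxy-2,4-bis(methoxymethoxy)phenyl]prop-2-ynamide | CON(C)C(=O)C#Cc1cc(OC)c(OCOC)cc1OCOC
F2 | step 13 | lithium 2-lithio-6-[(R)-lavandulyl]-3,5-bis(methoxymethoxy)phenoxide | C=C(C)[C@H](CC=C(C)C)Cc1c(OCOC)cc(OCOC)c([Li])c1O[Li]
F3 | step 14 | 8-[(R)-lavandulyl]-5,7,2',4'-tetrakis(methoxymethoxy)-5'-methoxyflavanone as the mixture of C2 epimers | C=C(C)[C@H](CC=C(C)C)Cc1c(OCOC)cc(OCOC)c2c1OC(c1cc(OC)c(OCOC)cc1OCOC)CC2=O
F4 | step 14 | (2R,4R)-2-[5-methoxy-2,4-bis(methoxymethoxy)phenyl]-5,7-bis(methoxymethoxy)-8-[(R)-lavandulyl]chroman-4-ol | C=C(C)[C@H](CC=C(C)C)Cc1c(OCOC)cc(OCOC)c2c1O[C@@H](c1cc(OC)c(OCOC)cc1OCOC)C[C@H]2O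
F5 | step 10 | 2,6-diiodo-3,5-bis(methoxymethoxy)phenol | COCOc1cc(OCOC)c(I)c(O)c1I
F6 | step 10 | tert-butyl[2,6-diiodo-3,5-bis(methoxymethoxy)phenoxy]dimethylsilane | COCOc1cc(OCOC)c(I)c(O[Si](C)(C)C(C)(C)C)c1I
F7 | step 10 | tert-butyl{2-iodo-6-[(R)-lavandulyl]-3,5-bis(methoxymethoxy)phenoxy}dimethylsilane | C=C(C)[C@H](CC=C(C)C)Cc1c(OCOC)cc(OCOC)c(I)c1O[Si](C)(C)C(C)(C)C
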